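In the beta run Q rises at first by about 0.0110 /min as a fraction of the X charged, bends after 12.0 min and levels near 11.5%. In that run the gap between X lost and Q formed stays near 6.50%. Against 10 mol% of D, that reads as 65.0% of the catalyst held steadily in a resting state, so I take the rate of making Q to follow E.

beta run (percent of the X charged)

| time / min | Q / % | X / % |
|---|---|---|
| 4.00 | 4.4 | 89.8 |
| 8.00 | 6.0 | 87.1 |
| 12.0 | 9.7 | 84.4 |
| 15.0 | 10.1 | 83.3 |
| 20.0 | 11.0 | 82.4 |
| 25.0 | 11.5 | 82.0 |

(each reading ± 0.5 percentage points)

- beta: X 0.20 M; G 0.50 equiv; E 0.55 equiv; D 10 mol%; run made earlier
- flask: X 0.20 M; G 0.500 equiv; E 1.10 equiv; D 10 mol%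

My own reckoning supposes that E ended that curve. On that supposition, of the 0.55 equiv of E charged, Q took as much as 11.5% of the X charged, and a side drain tied to G took the rest, 3.78 per Q, which I let scale with G over E. The flask then drains 1.89 per Q. At 20% converted, less the gap, the flask's Q is 13.5% of the X charged and its drain 0.255 equiv. The toll, drained E over E still present at that conversion, is 0.360. One percent more G takes that many percent off E, so I expect an order of −0.360.

- apparent order in G when 20% of the X are converted (percent change of the rate of making Q for one percent more G charged)

- what is bound to the catalyst counts as converted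
- no earlier run changes the charge of G; that part of a forecast is a guess

The forecast gives 0.7, with a range of 0.1 to 1.3: “No run varies G, so this is a guess”. My figure stands lower and has the opposite sign.

The flask gives −0.27, below the forecast's range.

    X + D ⇌ L (K = 13.0 /M, k = 0.140 /M/s)
    E + L ⇌ D + Q (K = 1.10, k = 0.0290 /M/s)
    G + D ⇌ Z (K = 160 /M, k = 0.120 /M/s)
    E + Z → D + J (k = 1.80 /M/s)

The drain is the step E + Z → D + J, which has made 0.0379 M of J in the flask by 8.00 min. Without that step the order is −1.0, not −0.27, so in the flask the step raises the order instead of lowering it as the toll supposed. With twice the G, the toll puts the rate at 20% converted at 0.640 of the flask's, and the simulated run gives a factor of 0.696.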